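**Retrosynthetic overview**
- Target ⇐ hydroxyl-directed, anti-selective reduction of the C5 ketone of an epoxyquinone acid ⇐ one acid step that removes a dimethyl ketal and a tert-butyl ester.
- C3–heptenyl bond ⇐ Stille coupling of the α-bromo enone epoxide with an (E)-heptenylstannane made from hept-1-yne.
- Oxirane ring (formed second; sets both ring-fusion stereocentres) ⇐ catalytic asymmetric nucleophilic epoxidation of a 2-alkyl-6-bromo quinone monoketal.
- C1–side-chain bond ⇐ chemoselective Stille allyl transfer at the α-iodo position from a γ-stannyl tiglate (four steps from 2-bromopropanoyl bromide and chloroacetaldehyde).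
- Carbocycle (formed first) ⇐ oxidative dearomatisation of a phenol assembled by Diels–Alder/ring-opening aromatisation of 2-methoxyfuran with methyl 3-bromopropiolate.

Assumption: the SMILES is read as the (1S,5R,6S)-epoxyquinol (7-oxabicyclo[4.1.0]hept-3-ene numbering: C1 quaternary oxirane carbon, C5 carbinol, C6 oxirane CH), with the C5 hydroxyl anti to the oxirane oxygen and both side-chain alkenes E.

**Step 1**
Reactants: 1 methyl prop-2-ynoate
Product: 2 methyl 3-bromoprop-2-ynoate
Conditions: NBS (1.1 equiv), AgNO3 (10 mol%), acetone, rt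
Reagents that add atoms: N-bromosuccinimide (O=C1CCC(=O)N1Br)
Why: Silver-catalysed electrophilic bromination of the terminal alkyne (silver acetylide intercepted by NBS) gives the 1-bromoalkyne without touching the ester.

**Step 2**
Reactants: 2 methyl 3-bromoprop-2-ynoate; 3 2-methoxyfuran
Product: 5 methyl 2-bromo-3-hydroxy-6-methoxybenzoate, via oxanorbornadiene adduct 4 (not isolated)
Conditions: CH2Cl2, 0 °C → rt; then cat. CF3CO2H, rt
Reagents that add atoms: none
Why: Normal-demand Diels–Alder reaction in which the nucleophilic C5 of 2-methoxyfuran bonds to the bromine-bearing β-carbon of the ynoate and the ester carbon to C2, followed by methoxy-assisted opening of the oxygen bridge and proton loss (ring-opening aromatisation), so that OH ends up para to OMe, Br ortho to OH and the ester ortho to OMe.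

**Step 3**
Reactants: 5 methyl 2-bromo-3-hydroxy-6-methoxybenzoate
Product: 6 2-bromo-3-(hydroxymethyl)-4-methoxyphenol
Conditions: i-Bu2AlH (4.5 equiv), CH2Cl2, −78 °C → rt
Reagents that add atoms: none
Why: Aluminium hydride reduction of the ester to the primary alcohol, in which the aryl bromide and aryl methyl ether are inert and the phenol is simply carried as its aluminium phenoxide.

**Step 4**
Reactants: 6 2-bromo-3-(hydroxymethyl)-4-methoxyphenol
Product: 8 2-bromo-3-(hydroxymethyl)-6-iodo-4,4-dimethoxycyclohexa-2,5-dien-1-one, via iodophenol 7 (not isolated)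
Conditions: NIS (1.05 equiv), MeOH, 0 °C; then PhI(OAc)2 (1.15 equiv), same flask, 0 °C
Reagents that add atoms: N-iodosuccinimide (O=C1CCC(=O)N1I); methanol (CO)
Why: Electrophilic aromatic iodination can only go to C6 (the single free position ortho to OH, since C2 bears Br and C4 bears OMe), and hypervalent-iodine oxidative dearomatisation of the resulting 4-methoxyphenol in methanol then traps the phenoxenium ion at C4 to give the p-quinone monoketal with the primary alcohol untouched.

**Step 5**
Reactants: 9 2-bromopropanoyl bromide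
Product: 10 tert-butyl 2-bromopropanoate
Conditions: t-BuOH (1.2 equiv), pyridine (1.2 equiv), CH2Cl2, 0 °C → rt
Reagents that add atoms: tert-butanol (CC(C)(C)O)
Why: Acylation of tert-butanol by the acid bromide (esterification) installs an ester that later falls in the same acid step as the ketal, the secondary bromide being untouched at 0 °C.

**Step 6**
Reactants: 10 tert-butyl 2-bromopropanoate
Product: 12 tert-butyl 2-(triphenylphosphoranylidene)propanoate, via phosphonium bromide 11 (not isolated)
Conditions: PPh3, PhMe, 80 °C; then NaOH (aq.), CH2Cl2, rt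
Reagents that add atoms: triphenylphosphine (c1ccc(cc1)P(c1ccccc1)c1ccccc1)
Why: SN2 quaternisation of PPh3 by the α-bromo ester followed by deprotonation gives the ester-stabilised ylide (standard Wittig reagent preparation).

**Step 7**
Reactants: 12 tert-butyl 2-(triphenylphosphoranylidene)propanoate; 13 chloroacetaldehyde (50 wt% in water)
Product: 14 tert-butyl (E)-4-chloro-2-methylbut-2-enoate
Conditions: CHCl3–H2O, rt → 50 °C
Reagents that add atoms: none
Why: Wittig olefination with an α-methyl ester-stabilised ylide is reliably (E)-selective (thermodynamic control, typically ≥95:5), placing CH2Cl trans to the ester, and the hindered ylide carbon does not displace the chloride.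

**Step 8**
Reactants: 14 tert-butyl (E)-4-chloro-2-methylbut-2-enoate
Product: 15 tert-butyl (E)-2-methyl-4-(tributylstannyl)but-2-enoate
Conditions: (Bu3Sn)2 (1.2 equiv), Pd2(dba)3 (2 mol%), THF, 40 °C
Reagents that add atoms: hexabutylditin (CCCC[Sn](CCCC)(CCCC)[Sn](CCCC)(CCCC)CCCC)
Why: Palladium-catalysed allylic stannylation, in which zerovalent palladium ionises the allylic chloride, the distannane transmetalates and reductive elimination occurs at the unsubstituted CH2 terminus, keeps the conjugated (E)-enoate.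

**Step 9**
Reactants: 8 2-bromo-3-(hydroxymethyl)-6-iodo-4,4-dimethoxycyclohexa-2,5-dien-1-one; 15 tert-butyl (E)-2-methyl-4-(tributylstannyl)but-2-enoate
Product: 16 tert-butyl (E)-4-[5-bromo-4-(hydroxymethyl)-3,3-dimethoxy-6-oxocyclohexa-1,4-dien-1-yl]-2-methylbut-2-enoate
Conditions: Pd2(dba)3 (5 mol%), AsPh3 (20 mol%), CuI (10 mol%), NMP, rt
Reagents that add atoms: none
Why: Stille coupling with allyl transfer, in which zerovalent palladium inserts selectively into the α-iodoenone C–I bond (the C–Br bond is inert at rt), CuI assists tin-to-palladium transfer and reductive elimination at the unsubstituted allyl terminus gives the linear, conjugated (E)-enoate rather than the quaternary α-isomer.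

**Step 10**
Reactants: 16 tert-butyl (E)-4-[5-bromo-4-(hydroxymethyl)-3,3-dimethoxy-6-oxocyclohexa-1,4-dien-1-yl]-2-methylbut-2-enoate
Product: 17 tert-butyl (E)-4-[(1S,6R)-3-bromo-4-(hydroxymethyl)-5,5-dimethoxy-2-oxo-7-oxabicyclo[4.1.0]hept-3-en-1-yl]-2-methylbut-2-enoate
Conditions: Ph3COOH (1.3 equiv), N-(9-anthracenylmethyl)cinchonidinium or -cinchoninium chloride (10 mol%, the pseudo-enantiomer that gives (1S,6R)-17), KOH (powder, 0.3 equiv), PhMe, −20 °C
Reagents that add atoms: trityl hydroperoxide (OOC(c1ccccc1)(c1ccccc1)c1ccccc1)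
Why: Proposed new method: catalytic enantioselective Weitz–Scheffer epoxidation of a 2-alkyl-6-bromo quinone monoketal under chiral ion-pair (phase-transfer) catalysis, in which the cinchona-derived cation pairs with Ph3COO−, its free C9–OH hydrogen-bonds to the dienone carbonyl and the flat dienone stacks on the anthracenyl wall, so the bulky peroxide adds to C5 (the only unsubstituted β-carbon, the bromo alkene being blocked at its β-carbon) on one face and the ammonium enolate then closes on oxygen with loss of Ph3CO−, which necessarily gives the cis-fused oxirane and sets C1 (quaternary) and C6 together; the (1S,6R) sense is to be confirmed on the first run by correlation with material from the fallback; the closest known reaction type is the Wynberg-type chiral quaternary ammonium epoxidation of enones, shown for unsubstituted quinone monoketal double bonds and naphthoquinones but not for an α-alkyl dienone double bond that forms a quaternary oxirane carbon.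

**Step 11**
Reactants: 18 hept-1-yne
Product: 19 tributyl[(E)-hept-1-en-1-yl]stannane
Conditions: Bu3SnH (1.05 equiv), PtCl2 (1 mol%), XPhos (2 mol%), THF, 50 °C
Reagents that add atoms: tributyltin hydride (CCCC[SnH](CCCC)CCCC)
Why: Platinum-catalysed hydrostannation adds Sn–H syn across the terminal alkyne and the bulky biaryl phosphine directs tin to the terminal carbon, giving the (E)-β-vinylstannane free of the α- and (Z)-isomers.

**Step 12**
Reactants: 17 tert-butyl (E)-4-[(1S,6R)-3-bromo-4-(hydroxymethyl)-5,5-dimethoxy-2-oxo-7-oxabicyclo[4.1.0]hept-3-en-1-yl]-2-methylbut-2-enoate; 19 tributyl[(E)-hept-1-en-1-yl]stannane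
Product: 20 tert-butyl (E)-4-[(1S,6R)-3-[(E)-hept-1-en-1-yl]-4-(hydroxymethyl)-5,5-dimethoxy-2-oxo-7-oxabicyclo[4.1.0]hept-3-en-1-yl]-2-methylbut-2-enoate
Conditions: Pd2(dba)3 (5 mol%), AsPh3 (20 mol%), PhMe, 100 °C
Reagents that add atoms: none
Why: Stille alkenyl–alkenyl coupling at the hindered α-bromo enone proceeds with retention of the (E) geometry of the stannane under neutral conditions that leave the oxirane stereocentres, ketal and ester untouched.

**Step 13**
Reactants: 20 tert-butyl (E)-4-[(1S,6R)-3-[(E)-hept-1-en-1-yl]-4-(hydroxymethyl)-5,5-dimethoxy-2-oxo-7-oxabicyclo[4.1.0]hept-3-en-1-yl]-2-methylbut-2-enoate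
Product: 21 (E)-4-[(1S,6R)-3-[(E)-hept-1-en-1-yl]-4-(hydroxymethyl)-2,5-dioxo-7-oxabicyclo[4.1.0]hept-3-en-1-yl]-2-methylbut-2-enoic acid
Conditions: CF3CO2H–CH2Cl2–H2O (10:10:1), 0 °C → rt
Reagents that add atoms: water (O)
Why: Acid hydrolysis of the dimethyl ketal (via the oxocarbenium ion) and acidolysis of the tert-butyl ester occur together, while the oxirane, now flanked by two carbonyl groups, is deactivated toward acid opening and keeps its configuration.

**Step 14**
Reactants: 21 (E)-4-[(1S,6R)-3-[(E)-hept-1-en-1-yl]-4-(hydroxymethyl)-2,5-dioxo-7-oxabicyclo[4.1.0]hept-3-en-1-yl]-2-methylbut-2-enoic acid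
Product: 22 (E)-4-[(1S,5R,6S)-3-[(E)-hept-1-en-1-yl]-5-hydroxy-4-(hydroxymethyl)-2-oxo-7-oxabicyclo[4.1.0]hept-3-en-1-yl]-2-methylbut-2-enoic acid
Conditions: i-Bu2AlH (5 equiv), THF, −78 °C
Reagents that add atoms: none
Why: Hydroxyl-directed aluminium hydride reduction, in which the primary alkoxide formed first chelates and activates the adjacent C5 carbonyl (regiocontrol, the acid being masked in situ as its aluminium carboxylate) and hydride is delivered from aluminium coordinated to the oxirane oxygen, i.e. on the oxirane face, which sets C5 as R with the new hydroxyl anti to the epoxide.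

**Compound list**
1 | methyl prop-2-ynoate | C#CC(=O)OC | starting material
2 | methyl 3-bromoprop-2-ynoate | BrC#CC(=O)OC | intermediate
3 | 2-methoxyfuran | COc1ccco1 | starting material
4 | methyl 3-bromo-1-methoxy-7-oxabicyclo[2.2.1]hepta-2,5-diene-2-carboxylate (racemic, not isolated) | COC(=O)C1=C(Br)C2OC1(OC)C=C2 | intermediate
5 | methyl 2-bromo-3-hydroxy-6-methoxybenzoate | COC(=O)c1c(Br)c(O)ccc1OC | intermediate
6 | 2-bromo-3-(hydroxymethyl)-4-methoxyphenol | OCc1c(Br)c(O)ccc1OC | intermediate
7 | 2-bromo-3-(hydroxymethyl)-6-iodo-4-methoxyphenol (not isolated) | OCc1c(Br)c(O)c(I)cc1OC | intermediate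
8 | 2-bromo-3-(hydroxymethyl)-6-iodo-4,4-dimethoxycyclohexa-2,5-dien-1-one | O=C1C(I)=CC(OC)(OC)C(CO)=C1Br | intermediate
9 | 2-bromopropanoyl bromide (racemic) | CC(Br)C(Br)=O | starting material
10 | tert-butyl 2-bromopropanoate (racemic) | CC(Br)C(=O)OC(C)(C)C | intermediate
11 | (1-tert-butoxy-1-oxopropan-2-yl)triphenylphosphonium bromide (racemic, not isolated) | CC(C(=O)OC(C)(C)C)[P+](c1ccccc1)(c1ccccc1)c1ccccc1.[Br-] | intermediate
12 | tert-butyl 2-(triphenylphosphoranylidene)propanoate | CC(C(=O)OC(C)(C)C)=P(c1ccccc1)(c1ccccc1)c1ccccc1 | intermediate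
13 | chloroacetaldehyde | ClCC=O | starting material
14 | tert-butyl (E)-4-chloro-2-methylbut-2-enoate | ClC/C=C(\C)C(=O)OC(C)(C)C | intermediate
15 | tert-butyl (E)-2-methyl-4-(tributylstannyl)but-2-enoate | CCCC[Sn](CCCC)(CCCC)C/C=C(\C)C(=O)OC(C)(C)C | intermediate
16 | tert-butyl (E)-4-[5-bromo-4-(hydroxymethyl)-3,3-dimethoxy-6-oxocyclohexa-1,4-dien-1-yl]-2-methylbut-2-enoate | O=C1C(C/C=C(\C)C(=O)OC(C)(C)C)=CC(OC)(OC)C(CO)=C1Br | intermediate
17 | tert-butyl (E)-4-[(1S,6R)-3-bromo-4-(hydroxymethyl)-5,5-dimethoxy-2-oxo-7-oxabicyclo[4.1.0]hept-3-en-1-yl]-2-methylbut-2-enoate | BrC1=C(CO)C(OC)(OC)[C@@H]2O[C@]2(C/C=C(\C)C(=O)OC(C)(C)C)C1=O | intermediate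
18 | hept-1-yne | CCCCCC#C | starting material
19 | tributyl[(E)-hept-1-en-1-yl]stannane | CCCCC/C=C/[Sn](CCCC)(CCCC)CCCC | intermediate
20 | tert-butyl (E)-4-[(1S,6R)-3-[(E)-hept-1-en-1-yl]-4-(hydroxymethyl)-5,5-dimethoxy-2-oxo-7-oxabicyclo[4.1.0]hept-3-en-1-yl]-2-methylbut-2-enoate | CCCCC/C=C/C1=C(CO)C(OC)(OC)[C@@H]2O[C@]2(C/C=C(\C)C(=O)OC(C)(C)C)C1=O | intermediate
21 | (E)-4-[(1S,6R)-3-[(E)-hept-1-en-1-yl]-4-(hydroxymethyl)-2,5-dioxo-7-oxabicyclo[4.1.0]hept-3-en-1-yl]-2-methylbut-2-enoic acid | CCCCC/C=C/C1=C(CO)C(=O)[C@@H]2O[C@]2(C/C=C(\C)C(=O)O)C1=O | intermediate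
22 | (E)-4-[(1S,5R,6S)-3-[(E)-hept-1-en-1-yl]-5-hydroxy-4-(hydroxymethyl)-2-oxo-7-oxabicyclo[4.1.0]hept-3-en-1-yl]-2-methylbut-2-enoic acid | CCCCC/C=C/C1=C(CO)[C@@H](O)[C@@H]2O[C@]2(C/C=C(\C)C(=O)O)C1=O | target

**Totals**
Total step count: 14.
Longest linear sequence: 9 steps (steps 1, 2, 3, 4, 9, 10, 12, 13, 14 from compound 1; the branch of steps 5, 6, 7, 8 followed by 9, 10, 12, 13, 14 from compound 9 is equally long).

**Three steps most likely to fail**

Step 10 (the proposed new epoxidation). The ion-pair catalyst may give low enantioselectivity or low rate on a trisubstituted dienone double bond. The fallback sets out from 16 and comes back at 17. It is the known stoichiometric, hydroxyl-directed tartrate-mediated nucleophilic epoxidation: 16 is treated with NaN(SiMe3)2 (2.2 equiv), diisopropyl tartrate (1.2 equiv, one enantiomer) and Ph3COOH (1.5 equiv) over 4 Å molecular sieves in PhMe at −65 °C. The sodium alkoxide of the hydroxymethyl group holds the chiral sodium tartrate–peroxide aggregate, which delivers oxygen to the C5=C6 bond; which tartrate antipode gives the (1S,6R) sense is not established here, so the one that shows this sense in a pilot run is used. No new compound is made (F0).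

Step 9 (allyl transfer from the γ-stannyl tiglate). The risks are coupling at the ester-bearing allyl terminus, loss of (E) geometry and slow transmetalation of an electron-poor allylstannane. The fallback sets out from 8 and comes back at 16. Stille coupling of 8 with allyltributylstannane (CH2=CHCH2SnBu3; Pd2(dba)3, AsPh3, CuI, NMP, rt), a known reaction of α-iodoenones with no regiochemical ambiguity, gives 6-allyl-2-bromo-3-(hydroxymethyl)-4,4-dimethoxycyclohexa-2,5-dien-1-one F1. Cross-metathesis of F1 with tert-butyl 2-methylprop-2-enoate F2 (made from methacryloyl chloride, tert-butanol and pyridine) under the second-generation Hoveyda–Grubbs catalyst (CH2Cl2, 40 °C) then gives 16 as the (E)-trisubstituted enoate; the electron-poor ring alkenes do not take part.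

Step 14 (regio- and face-selective reduction on the free hydroxy acid). The risks are attack at the C2 carbonyl, hydride delivery anti to the oxirane (giving the C5 epimer) and interference by the free acid. The fallback sets out from 20 and comes back at 22, and sets C5 by inversion instead of by directed delivery.
- The ketal alone is hydrolysed (aq. oxalic acid on SiO2, CH2Cl2, rt) to tert-butyl (E)-4-[(1S,6R)-3-[(E)-hept-1-en-1-yl]-4-(hydroxymethyl)-2,5-dioxo-7-oxabicyclo[4.1.0]hept-3-en-1-yl]-2-methylbut-2-enoate F3.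
- Luche reduction (NaBH4, CeCl3·7H2O, MeOH, −78 °C), in which external hydride attacks anti to the oxirane, gives the syn diol tert-butyl (E)-4-[(1S,5S,6S)-3-[(E)-hept-1-en-1-yl]-5-hydroxy-4-(hydroxymethyl)-2-oxo-7-oxabicyclo[4.1.0]hept-3-en-1-yl]-2-methylbut-2-enoate F4.
- Double Mitsunobu esterification (4-nitrobenzoic acid, PPh3, DIAD, THF, 0 °C) inverts C5 and gives tert-butyl (E)-4-[(1S,5R,6S)-3-[(E)-hept-1-en-1-yl]-5-(4-nitrobenzoyloxy)-4-[(4-nitrobenzoyloxy)methyl]-2-oxo-7-oxabicyclo[4.1.0]hept-3-en-1-yl]-2-methylbut-2-enoate F5.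
- Methanolysis (K2CO3, MeOH, 0 °C) gives tert-butyl (E)-4-[(1S,5R,6S)-3-[(E)-hept-1-en-1-yl]-5-hydroxy-4-(hydroxymethyl)-2-oxo-7-oxabicyclo[4.1.0]hept-3-en-1-yl]-2-methylbut-2-enoate F6.
- CF3CO2H–CH2Cl2 (1:4), 0 °C, then frees the acid 22.

Further compounds
F1 | step 9 | 6-allyl-2-bromo-3-(hydroxymethyl)-4,4-dimethoxycyclohexa-2,5-dien-1-one | O=C1C(CC=C)=CC(OC)(OC)C(CO)=C1Br
F2 | step 9 | tert-butyl 2-methylprop-2-enoate | C=C(C)C(=O)OC(C)(C)C
F0 | step 10 | none | none
F3 | step 14 | tert-butyl (E)-4-[(1S,6R)-3-[(E)-hept-1-en-1-yl]-4-(hydroxymethyl)-2,5-dioxo-7-oxabicyclo[4.1.0]hept-3-en-1-yl]-2-methylbut-2-enoate | CCCCC/C=C/C1=C(CO)C(=O)[C@@H]2O[C@]2(C/C=C(\C)C(=O)OC(C)(C)C)C1=O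
F4 | step 14 | tert-butyl (E)-4-[(1S,5S,6S)-3-[(E)-hept-1-en-1-yl]-5-hydroxy-4-(hydroxymethyl)-2-oxo-7-oxabicyclo[4.1.0]hept-3-en-1-yl]-2-methylbut-2-enoate | CCCCC/C=C/C1=C(CO)[C@H](O)[C@@H]2O[C@]2(C/C=C(\C)C(=O)OC(C)(C)C)C1=O
F5 | step 14 | tert-butyl (E)-4-[(1S,5R,6S)-3-[(E)-hept-1-en-1-yl]-5-(4-nitrobenzoyloxy)-4-[(4-nitrobenzoyloxy)methyl]-2-oxo-7-oxabicyclo[4.1.0]hept-3-en-1-yl]-2-methylbut-2-enoate | CCCCC/C=C/C1=C(COC(=O)c3ccc(cc3)[N+](=O)[O-])[C@@H](OC(=O)c3ccc(cc3)[N+](=O)[O-])[C@@H]2O[C@]2(C/C=C(\C)C(=O)OC(C)(C)C)C1=O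
F6 | step 14 | tert-butyl (E)-4-[(1S,5R,6S)-3-[(E)-hept-1-en-1-yl]-5-hydroxy-4-(hydroxymethyl)-2-oxo-7-oxabicyclo[4.1.0]hept-3-en-1-yl]-2-methylbut-2-enoate | CCCCC/C=C/C1=C(CO)[C@@H](O)[C@@H]2O[C@]2(C/C=C(\C)C(=O)OC(C)(C)C)C1=O
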